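**Retrosynthetic overview**
1. The target is the hydrogen malonate of (5S,9S,10S)-labda-7,13E-dien-15-ol. The C15–O acyl bond is cut to the allylic alcohol and Meldrum's acid, and the alcohol is traced back to its diphosphate ester (enzymatic P–O hydrolysis).
2. Feature that carries the strategy: the trans-fused rings A and B with the stereocenters C5, C9 and C10, the ring B alkene C7=C8 and the intact E-configured allylic terminus C13=C14–C15–O map atom for atom onto an all-E geranylgeranyl chain held in a chair–chair fold.
3. Key disconnection: C4–C5 and C9–C10 are cut together, back to geranylgeranyl diphosphate, in the sense of an enzymatic proton-initiated cationic bicyclisation that ends by loss of H7.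
4. Ring order: ring A closes first (C4–C5) and ring B second (C9–C10), in one cascade that sets all three stereocenters.
5. Geranylgeranyl diphosphate comes from commercial all-E geranylgeraniol through the allylic chloride and displacement with a diphosphate salt.

Key step: step 3

Remark on the chemistry (assumption): the phosphate esters 3, 4 and 5 and inorganic phosphate exist as ammonium salts in buffered water and are drawn as free acids, and the cyclase of step 3 is taken to be available as a purified recombinant protein of the normal (5S,9S,10S) series, expressed from a synthetic gene.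

Step 1
Reactants: 1 (2E,6E,10E)-geranylgeraniol
Product: 2 (2E,6E,10E)-geranylgeranyl chloride
Conditions: NCS, Me2S, CH2Cl2, −30 to 0 °C; pentane work-up, used crude at once
Reagents that add atoms: N-chlorosuccinimide, O=C1CCC(=O)N1Cl
Why: Corey–Kim chlorination, in which the alcohol adds to the sulfonium salt formed from NCS and Me2S and chloride then displaces dimethyl sulfoxide from the primary allylic carbon by SN2 under neutral conditions, so that no allylic transposition, no E/Z isomerisation and no attack on the three other trisubstituted alkenes is expected, and no stereocenter is formed.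

Step 2
Reactants: 2 (2E,6E,10E)-geranylgeranyl chloride
Product: 3 (2E,6E,10E)-geranylgeranyl diphosphate
Conditions: (Bu4N)3HP2O7, MeCN, rt; Dowex 50W-X8 (NH4+ form), aq NH4HCO3/iPrOH; cellulose chromatography, lyophilisation
Reagents that add atoms: tris(tetrabutylammonium) hydrogen diphosphate, CCCC[N+](CCCC)(CCCC)CCCC.CCCC[N+](CCCC)(CCCC)CCCC.CCCC[N+](CCCC)(CCCC)CCCC.OP(=O)([O-])OP(=O)([O-])[O-]
Why: Davisson–Poulter diphosphorylation, in which the diphosphate trianion, soluble in dry acetonitrile as its tetrabutylammonium salt, displaces the primary allylic chloride by SN2 with the E geometry retained, and exchange of the cations for ammonium on the resin (the remaining tetrabutylammonium ions stay bound to it) gives the water-soluble salt that the cyclase accepts; no stereocenter is formed.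

Step 3
Reactants: 3 (2E,6E,10E)-geranylgeranyl diphosphate
Product: 4 (5S,9S,10S)-labda-7,13E-dien-15-yl diphosphate
Conditions: recombinant (5S,9S,10S)-labda-7,13E-dienyl diphosphate synthase (class 2 diterpene cyclase), HEPES pH 7.2, KCl, MgCl2, DTT, glycerol, 30 °C, slow feed of 3; ultrafiltration, C18 solid-phase extraction
Reagents that add atoms: none
Why: The aspartate general acid of the DxDD motif protonates C3 of the terminal alkene of 3, which the active site holds in a chair–chair fold; the C4 cation is captured by the C5=C10 alkene (C4–C5 bond, ring A, 6-endo-trig), the resulting C10 cation by the C8=C9 alkene (C9–C10 bond, ring B, 6-endo-trig), and the labda-13E-en-8-yl cation gives up H7 to the active-site base to leave the C7=C8 alkene. The closest known reaction type is protonation-initiated (class 2) diterpene synthase catalysis of the copalyl diphosphate synthase family, for which 3 is the native substrate and of which members that release the 7,13E-dienyl diphosphate are known. C5 and C10 are set by anti addition across the E-configured C5=C10 alkene in the chair of ring A and C9 by anti addition across the E-configured C8=C9 alkene in the chair of ring B, which gives the trans ring fusion with H5 and H9 on the face opposite to the C20 methyl group. The absolute sense (5S,9S,10S) is fixed by the protein, which binds only one of the two mirror-image chair–chair conformers. The step needs termination by loss of H7 in preference to loss of a C17 proton or capture of water at C8, which the placement of the catalytic base secures, and it needs the diphosphate and the C13=C14 alkene to stay untouched, which follows from the absence of a diphosphate-ionising (class 1) site and from the diphosphate anchor that keeps the allylic terminus away from the cationic centres.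

Step 4
Reactants: 4 (5S,9S,10S)-labda-7,13E-dien-15-yl diphosphate
Product: 6 (5S,9S,10S)-labda-7,13E-dien-15-ol, via labda-7,13E-dien-15-yl phosphate 5 (not isolated)
Conditions: calf intestinal alkaline phosphatase, Tris pH 8.5, MgCl2, 37 °C, hexane overlay; extraction, silica
Reagents that add atoms: none
Why: Enzymatic phosphomonoester hydrolysis, in which alkaline phosphatase removes the terminal phosphate and then the second one by attack at phosphorus, so that the C15–O bond is never broken and neither allylic transposition nor loss of the E geometry can occur, while the mildly basic buffer keeps the acid-labile allylic diphosphate and the C7=C8 alkene away from protic ionisation; no stereocenter is touched.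

Step 5
Reactants: 6 (5S,9S,10S)-labda-7,13E-dien-15-ol; 7 Meldrum's acid (2,2-dimethyl-1,3-dioxane-4,6-dione)
Product: 8 (5S,9S,10S)-labda-7,13E-dien-15-yl hydrogen malonate (target CNP0279336.1)
Conditions: toluene, 100 °C; extraction into aq NaHCO3, cold acidification to pH 3, EtOAc
Reagents that add atoms: none
Why: Alcoholysis of Meldrum's acid, in which the primary allylic alcohol adds to one of the activated ring carbonyls and the ring-opened hemiketal ester collapses with loss of acetone to give the malonic half ester directly, without protecting group or coupling agent and below the temperature at which the half ester decarboxylates; the stereocenters and both alkenes are spectators.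

**Compound list**
1 | (2E,6E,10E)-geranylgeraniol | CC(C)=CCC/C(C)=C/CC/C(C)=C/CC/C(C)=C/CO | starting material
2 | (2E,6E,10E)-geranylgeranyl chloride | CC(C)=CCC/C(C)=C/CC/C(C)=C/CC/C(C)=C/CCl | intermediate
3 | (2E,6E,10E)-geranylgeranyl diphosphate (handled as the ammonium salt, drawn as the free acid) | CC(C)=CCC/C(C)=C/CC/C(C)=C/CC/C(C)=C/COP(=O)(O)OP(=O)(O)O | intermediate
4 | (5S,9S,10S)-labda-7,13E-dien-15-yl diphosphate (trans-decalin, C20 methyl on the face opposite to H5 and H9, ring B alkene C7=C8, E side-chain alkene) | CC1=CC[C@H]2C(C)(C)CCC[C@]2(C)[C@H]1CC/C(C)=C/COP(=O)(O)OP(=O)(O)O | intermediate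
5 | (5S,9S,10S)-labda-7,13E-dien-15-yl phosphate | CC1=CC[C@H]2C(C)(C)CCC[C@]2(C)[C@H]1CC/C(C)=C/COP(=O)(O)O | intermediate
6 | (5S,9S,10S)-labda-7,13E-dien-15-ol | CC1=CC[C@H]2C(C)(C)CCC[C@]2(C)[C@H]1CC/C(C)=C/CO | intermediate
7 | Meldrum's acid (2,2-dimethyl-1,3-dioxane-4,6-dione) | CC1(C)OC(=O)CC(=O)O1 | starting material
8 | (5S,9S,10S)-labda-7,13E-dien-15-yl hydrogen malonate | CC1=CC[C@H]2C(C)(C)CCC[C@]2(C)[C@H]1CC/C(C)=C/COC(=O)CC(=O)O | target

**Step count**
Total steps: 5. Longest linear sequence: 5 steps (1 → 2 → 3 → 4 → 6 → 8).

**Steps most likely to fail**

Step 3. The cascade may stall before 3 is consumed, because class 2 cyclases are inhibited by their own substrate at the magnesium concentrations they need and lose activity over a long feed. Termination may also leak towards loss of a C17 proton. The fallback sets out from 3 and comes back at 6, and it takes the alkene-forming event out of the enzyme. Compound 3 would be cyclised with a labd-13E-en-8α-ol diphosphate synthase, a class 2 cyclase of the same fold in which the C8 cation is quenched by water (the enzyme type that leads to sclareol in clary sage). This should give 8α-hydroxylabd-13E-en-15-yl diphosphate F1, the (5S,8R,9R,10S) isomer. Alkaline phosphatase would take it through 8α-hydroxylabd-13E-en-15-yl phosphate F2 to labd-13E-ene-8α,15-diol F3. Ac2O in pyridine at 0 °C should acetylate only the primary allylic hydroxyl and give 8α-hydroxylabd-13E-en-15-yl acetate F4. Dehydration of the tertiary alcohol with SOCl2 and pyridine in CH2Cl2 at −40 °C is expected to give labda-7,13E-dien-15-yl acetate F5 as one component of a mixture with its C8=C17 isomer, from which it would be separated on AgNO3-impregnated silica. K2CO3 in MeOH would then release 6.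

Step 2. Solvolysis, SN2′ attack or elimination of the allylic chloride, and hydrolysis of the diphosphate ester to the monophosphate during cation exchange and chromatography, may erode the material before the key step. The fallback sets out from 1 and comes back at 3, and it avoids the allylic halide altogether. Alcohol 1 would be phosphorylated directly with bis(triethylammonium) hydrogen phosphate activated by trichloroacetonitrile in MeCN at rt. Successive phosphoryl transfers lead through geranylgeranyl phosphate F6 to 3, which would be separated from mono- and triphosphate on silica with iPrOH/conc. NH4OH/water.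

Step 5. At the temperature needed to open Meldrum's acid, the half ester may decarboxylate to the acetate, and the acidic medium may ionise the allylic C15–O bond or shift the C7=C8 alkene. The fallback sets out from 6 (with 7 as the malonyl source) and comes back at 8, and it never heats or acidifies the terpene. Meldrum's acid 7 would be heated with 2-(trimethylsilyl)ethanol to give 2-(trimethylsilyl)ethyl hydrogen malonate F7. Steglich coupling of F7 with 6 (DCC, DMAP, CH2Cl2, 0 °C) should give labda-7,13E-dien-15-yl 2-(trimethylsilyl)ethyl malonate F8. Bu4NF in THF at 0 °C would then remove the silylethyl group by fluoride-induced fragmentation and give 8 after mild acidification.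

**Further compounds**
F1 | step 3 | (5S,8R,9R,10S)-8α-hydroxylabd-13E-en-15-yl diphosphate | C[C@@]1(O)CC[C@H]2C(C)(C)CCC[C@]2(C)[C@H]1CC/C(C)=C/COP(=O)(O)OP(=O)(O)O
F2 | step 3 | (5S,8R,9R,10S)-8α-hydroxylabd-13E-en-15-yl phosphate | C[C@@]1(O)CC[C@H]2C(C)(C)CCC[C@]2(C)[C@H]1CC/C(C)=C/COP(=O)(O)O
F3 | step 3 | (5S,8R,9R,10S)-labd-13E-ene-8α,15-diol | C[C@@]1(O)CC[C@H]2C(C)(C)CCC[C@]2(C)[C@H]1CC/C(C)=C/CO
F4 | step 3 | (5S,8R,9R,10S)-8α-hydroxylabd-13E-en-15-yl acetate | C[C@@]1(O)CC[C@H]2C(C)(C)CCC[C@]2(C)[C@H]1CC/C(C)=C/COC(C)=O
F5 | step 3 | (5S,9S,10S)-labda-7,13E-dien-15-yl acetate | CC1=CC[C@H]2C(C)(C)CCC[C@]2(C)[C@H]1CC/C(C)=C/COC(C)=O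
F6 | step 2 | (2E,6E,10E)-geranylgeranyl phosphate | CC(C)=CCC/C(C)=C/CC/C(C)=C/CC/C(C)=C/COP(=O)(O)O
F7 | step 5 | 2-(trimethylsilyl)ethyl hydrogen malonate | C[Si](C)(C)CCOC(=O)CC(=O)O
F8 | step 5 | (5S,9S,10S)-labda-7,13E-dien-15-yl 2-(trimethylsilyl)ethyl malonate | CC1=CC[C@H]2C(C)(C)CCC[C@]2(C)[C@H]1CC/C(C)=C/COC(=O)CC(=O)OCC[Si](C)(C)C
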